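**Retrosynthetic overview** — daucane numbering: C1 = quaternary ring-fusion carbon carrying the C15 methyl, C4 = carbinol carbon carrying the isopropyl group, C5 = ring-fusion CH, C6–C10 = rest of the seven-membered ring, C14 = carbon on C8; β = face of C15.
1. Target 24 ⇒ triol 21 (both angelates last) ⇒ bicyclic ketol 16 (C14 ester → methyl, C6 ketone → 6α-OH by hydroxyl-directed reduction).
2. 16 ⇒ acyclic diene ketone 9 + vinyldiazoacetate 13 in one tandem operation: carbenoid cyclopropanation, divinylcyclopropane Cope rearrangement, Mukaiyama aldol; ring order: transient cyclopropane (C6–C7–C8) → seven-membered ring → five-membered ring.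
3. Enabling feature: the seven-membered ring is a masked cyclohepta-1,4-diene (C8=C9 alkene and a C5=C6 enol at the C6 oxygen flank the C7 methylene), so C1–C10 is the sigma bond of a Cope rearrangement; C4(OH)–C5–C6(O) is an aldol retron, so the enol silane that the rearrangement delivers at C5 closes the five-membered ring onto the side-chain ketone (C4–C5 bond).
4. 9 comes from methacrolein, 2-methyl-1,3-dithiane, an amide acetal (Eschenmoser–Claisen sets the E alkene) and isopropyllithium; 13 from ethyl diazoacetate and a siloxyacetaldehyde.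

Key step: step 8

Assumption: the sense of induction of Rh2(S-DOSP)4 (dirhodium tetrakis[(S)-N-(4-dodecylbenzenesulfonyl)prolinate]) is assigned by analogy with styrene/aryldiazoacetate cyclopropanation, the diene vinyl group taking the place of the styrene aryl group; should the opposite sense be found, Rh2(R-DOSP)4 is used instead.

Step 1
Reactants: 1 2-methyl-1,3-dithiane; 2 methacrolein
Product: 3 2-methyl-1-(2-methyl-1,3-dithian-2-yl)prop-2-en-1-ol (racemic)
Conditions: n-BuLi, THF, −30 °C; then 2, −78 °C; H2O
Reagents that add atoms: none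
Why: Corey–Seebach 1,2-addition of the lithiated dithiane (acetyl anion equivalent) to the enal should give the allylic alcohol; its stereocentre is racemic and is destroyed in step 2.

Step 2
Reactants: 3 allylic alcohol; 4 N,N-dimethylacetamide dimethyl acetal
Product: 5 (E)-N,N,4-trimethyl-5-(2-methyl-1,3-dithian-2-yl)pent-4-enamide
Conditions: xylenes, 140 °C, MeOH distilled off
Reagents that add atoms: none
Why: Eschenmoser–Claisen [3,3] rearrangement through a chair transition state with the bulky dithianyl group equatorial should give the E trisubstituted alkene and adds C3 and C4 as the amide chain.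

Step 3
Reactants: 5 dithianyl amide
Product: 6 (E)-N,N,4-trimethyl-6-oxohept-4-enamide
Conditions: MeI, CaCO3, MeCN/H2O, 45 °C
Reagents that add atoms: water, O
Why: S-methylation and hydrolysis of the dithioketal should unmask the methyl ketone as the E enone; the tertiary amide is inert.

Step 4
Reactants: 6 enone amide
Product: 7 (E)-6-[(tert-butyldimethylsilyl)oxy]-N,N,4-trimethylhepta-4,6-dienamide
Conditions: i-Pr2NLi, THF, −78 °C; then TBSOTf, −78 °C
Reagents that add atoms: tert-butyldimethylsilyl trifluoromethanesulfonate (TBSOTf), CC(C)(C)[Si](C)(C)OS(=O)(=O)C(F)(F)F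
Why: kinetic deprotonation of the enone at the α′ methyl group (the amide α-hydrogens are far less acidic) and O-silylation should give the 2-siloxy-1,3-diene.

Step 5
Reactants: 7 siloxy diene amide; 8 isopropyllithium
Product: 9 (E)-8-[(tert-butyldimethylsilyl)oxy]-2,6-dimethylnona-6,8-dien-3-one
Conditions: Et2O, −78 °C; H2O
Reagents that add atoms: none
Why: addition of an alkyllithium to a tertiary amide gives a tetrahedral intermediate that collapses to the ketone only on work-up; introducing the ketone after the enol ether avoids having to differentiate two enolisable ketones.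

Step 6
Reactants: 10 ethyl diazoacetate; 11 (tert-butyldimethylsilyloxy)acetaldehyde
Product: 12 ethyl 4-[(tert-butyldimethylsilyl)oxy]-2-diazo-3-hydroxybutanoate (racemic)
Conditions: DBU (10 mol %), MeCN, 23 °C
Reagents that add atoms: none
Why: base-catalysed aldol-type addition of the diazoacetate carbon to an aldehyde is a standard route to β-hydroxy-α-diazo esters.

Step 7
Reactants: 12 β-hydroxy diazo ester
Product: 13 ethyl (E)-4-[(tert-butyldimethylsilyl)oxy]-2-diazobut-3-enoate
Conditions: POCl3, Et3N, CH2Cl2, 0 °C
Reagents that add atoms: none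
Why: dehydration of a β-hydroxy-α-diazo ester is the usual entry to vinyldiazoacetates; only the CH2OSi hydrogens can be lost, and the conjugated E enol ether (needed for the Cope step) is expected as the less hindered isomer.

Step 8
Reactants: 9 diene ketone; 13 vinyldiazoacetate
Product: 16 ethyl 10α-[(tert-butyldimethylsilyl)oxy]-4β-hydroxy-6-oxo-5αH-dauc-8-en-14-oate, via cis-divinylcyclopropane 14 (not isolated), via cycloheptadiene enol silane 15 (not isolated)
Conditions: Rh2(S-DOSP)4 (1 mol %), heptane, −40 to 23 °C, slow addition of 13; then 80 °C; then CH2Cl2, TiCl4, −78 °C; H2O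
Reagents that add atoms: none
Why: The rhodium carbenoid from 13 should cyclopropanate only the electron-rich 1,1-disubstituted silyl enol ether alkene of 9 (its trisubstituted alkene and the trans enol ether of 13 are poor partners), the catalyst fixing C6 and C8 of cis-divinylcyclopropane 14, which undergoes the [3,3] Cope rearrangement through the boat transition state to 15 and so places a silyl enol ether regiospecifically at C5=C6; TiCl4 then activates the side-chain ketone for an intramolecular Mukaiyama aldol that forms C4–C5. The closest known reaction types are the dirhodium-catalysed tandem cyclopropanation/Cope rearrangement (formal [4+3] cycloaddition) of vinyldiazoacetates with oxygenated dienes and with dienes carrying a trisubstituted terminus, and the TiCl4-mediated Mukaiyama aldol of silyl enol ethers with ketones. The seven-membered ring is closed by the sigmatropic ring expansion of the cyclopropane (C1–C10 formed, C6–C8 broken) and the five-membered ring by a 5-(enolexo)-exo-trig aldol. C1 and C10 are set in the Cope step, absolutely by the catalyst-controlled cyclopropane and relatively by the alkene geometries (the E side chain and the E siloxy group end cis, the Z methyl trans to the C10 oxygen). C5 and C4 are set in the aldol: in the boat conformer left by the rearrangement the C1–C10 bond stands nearly perpendicular to the enol ether plane and the tether is pseudo-equatorial, so the ketone should add to the C5 face anti to C10 (trans ring fusion), with the isopropyl group turned away from C6 and the oxygen syn to the C6 oxygen in the titanium chelate (4β-OH). The step needs the cis-divinyl diastereomer of 14 and carbenoid-site rather than vinylogous reactivity, which the hydrocarbon solvent, the prolinate catalyst and the E-substituted vinyl terminus of 13 are expected to secure, while the choice between C5 and C7 as nucleophile is removed by the rearrangement itself.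

Step 9
Reactants: 16 bicyclic ketol
Product: 17 ethyl 10α-[(tert-butyldimethylsilyl)oxy]-4β,6α-dihydroxy-5αH-dauc-8-en-14-oate
Conditions: Me4NBH(OAc)3, MeCN/AcOH, −20 °C
Reagents that add atoms: none
Why: Evans–Saksena reduction: the C4 alkoxyborohydride should deliver hydride intramolecularly to the β face of the C6 ketone, giving the 1,3-anti diol (6α-OH); the enoate and silyl ether are untouched.

Step 10
Reactants: 17 diol ester
Product: 18 10α-[(tert-butyldimethylsilyl)oxy]-5αH-dauc-8-ene-4β,6α,14-triol
Conditions: i-Bu2AlH (excess), CH2Cl2, −78 to 0 °C; aq. potassium sodium tartrate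
Reagents that add atoms: none
Why: 1,2-reduction of the α,β-unsaturated ester by i-Bu2AlH should give the primary allylic alcohol without touching the alkene.

Step 11
Reactants: 18 triol
Product: 20 10α-[(tert-butyldimethylsilyl)oxy]-5αH-dauc-8-ene-4β,6α-diol, via allylic mesylate 19 (not isolated)
Conditions: MsCl (1.05 equiv), Et3N, THF, −40 °C; then LiEt3BH, −40 to 0 °C
Reagents that add atoms: none
Why: the primary allylic hydroxyl should be sulfonylated selectively (C6–OH is hindered, C4–OH tertiary) and the mesylate displaced by hydride in an SN2 reduction, giving the C14 methyl group without allylic transposition.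

Step 12
Reactants: 20 silyl ether diol
Product: 21 5αH-dauc-8-ene-4β,6α,10α-triol
Conditions: Bu4NF, THF, 23 to 50 °C
Reagents that add atoms: none
Why: fluoride cleavage of the secondary silyl ether; no other group is affected.

Step 13
Reactants: 21 triol; 22 angelic acid
Product: 24 (1S,4R,5S,6S,10R)-6α,10α-bis(angeloyloxy)-5αH-dauc-8-en-4β-ol (the target), via mixed anhydride 23 (not isolated)
Conditions: 22 (4 equiv), 2,4,6-trichlorobenzoyl chloride (4 equiv), Et3N (8 equiv), toluene, 23 °C; then 21 (1 equiv), 80 °C
Reagents that add atoms: angelic acid (second equivalent of 22), C/C=C(/C)C(=O)O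
Why: Yamaguchi mixed-anhydride esterification without a nucleophilic catalyst, in which one molecule of 23 is consumed per secondary hydroxyl so that two angeloyl units from 22 enter the product, should acylate C6–OH and C10–OH with retention of the Z (angelate) geometry while the tertiary C4 hydroxyl stays free.

**Compound list**
1 | 2-methyl-1,3-dithiane | CC1SCCCS1 | starting material
2 | methacrolein | CC(=C)C=O | starting material
3 | 2-methyl-1-(2-methyl-1,3-dithian-2-yl)prop-2-en-1-ol (racemic) | CC(=C)C(O)C1(C)SCCCS1 | intermediate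
4 | N,N-dimethylacetamide dimethyl acetal | COC(C)(OC)N(C)C | starting material
5 | (E)-N,N,4-trimethyl-5-(2-methyl-1,3-dithian-2-yl)pent-4-enamide | CN(C)C(=O)CC/C(C)=C/C1(C)SCCCS1 | intermediate
6 | (E)-N,N,4-trimethyl-6-oxohept-4-enamide | CN(C)C(=O)CC/C(C)=C/C(C)=O | intermediate
7 | (E)-6-[(tert-butyldimethylsilyl)oxy]-N,N,4-trimethylhepta-4,6-dienamide | CN(C)C(=O)CC/C(C)=C/C(=C)O[Si](C)(C)C(C)(C)C | intermediate
8 | isopropyllithium | [Li]C(C)C | starting material
9 | (E)-8-[(tert-butyldimethylsilyl)oxy]-2,6-dimethylnona-6,8-dien-3-one | CC(C)C(=O)CC/C(C)=C/C(=C)O[Si](C)(C)C(C)(C)C | intermediate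
10 | ethyl diazoacetate | CCOC(=O)C=[N+]=[N-] | starting material
11 | (tert-butyldimethylsilyloxy)acetaldehyde | CC(C)(C)[Si](C)(C)OCC=O | starting material
12 | ethyl 4-[(tert-butyldimethylsilyl)oxy]-2-diazo-3-hydroxybutanoate (racemic) | CCOC(=O)C(=[N+]=[N-])C(O)CO[Si](C)(C)C(C)(C)C | intermediate
13 | ethyl (E)-4-[(tert-butyldimethylsilyl)oxy]-2-diazobut-3-enoate | CCOC(=O)C(=[N+]=[N-])/C=C/O[Si](C)(C)C(C)(C)C | intermediate
14 | ethyl (1S,2R)-2-[(tert-butyldimethylsilyl)oxy]-1-{(E)-2-[(tert-butyldimethylsilyl)oxy]ethenyl}-2-[(E)-2,6-dimethyl-5-oxohept-1-en-1-yl]cyclopropane-1-carboxylate | CC(C)C(=O)CC/C(C)=C/[C@]1(O[Si](C)(C)C(C)(C)C)C[C@]1(C(=O)OCC)/C=C/O[Si](C)(C)C(C)(C)C | intermediate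
15 | ethyl (3R,4S)-3,6-bis[(tert-butyldimethylsilyl)oxy]-4-methyl-4-(4-methyl-3-oxopentyl)cyclohepta-1,5-diene-1-carboxylate | CC(C)C(=O)CC[C@@]1(C)C=C(O[Si](C)(C)C(C)(C)C)CC(C(=O)OCC)=C[C@H]1O[Si](C)(C)C(C)(C)C | intermediate
16 | ethyl 10α-[(tert-butyldimethylsilyl)oxy]-4β-hydroxy-6-oxo-5αH-dauc-8-en-14-oate | O=C1CC(C(=O)OCC)=C[C@@H](O[Si](C)(C)C(C)(C)C)[C@@]2(C)CC[C@@](O)(C(C)C)[C@H]12 | intermediate
17 | ethyl 10α-[(tert-butyldimethylsilyl)oxy]-4β,6α-dihydroxy-5αH-dauc-8-en-14-oate | O[C@H]1CC(C(=O)OCC)=C[C@@H](O[Si](C)(C)C(C)(C)C)[C@@]2(C)CC[C@@](O)(C(C)C)[C@H]12 | intermediate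
18 | 10α-[(tert-butyldimethylsilyl)oxy]-5αH-dauc-8-ene-4β,6α,14-triol | O[C@H]1CC(CO)=C[C@@H](O[Si](C)(C)C(C)(C)C)[C@@]2(C)CC[C@@](O)(C(C)C)[C@H]12 | intermediate
19 | 10α-[(tert-butyldimethylsilyl)oxy]-4β,6α-dihydroxy-5αH-dauc-8-en-14-yl methanesulfonate | O[C@H]1CC(COS(C)(=O)=O)=C[C@@H](O[Si](C)(C)C(C)(C)C)[C@@]2(C)CC[C@@](O)(C(C)C)[C@H]12 | intermediate
20 | 10α-[(tert-butyldimethylsilyl)oxy]-5αH-dauc-8-ene-4β,6α-diol | O[C@H]1CC(C)=C[C@@H](O[Si](C)(C)C(C)(C)C)[C@@]2(C)CC[C@@](O)(C(C)C)[C@H]12 | intermediate
21 | 5αH-dauc-8-ene-4β,6α,10α-triol | O[C@H]1CC(C)=C[C@@H](O)[C@@]2(C)CC[C@@](O)(C(C)C)[C@H]12 | intermediate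
22 | angelic acid, (Z)-2-methylbut-2-enoic acid | C/C=C(/C)C(=O)O | starting material
23 | angelic 2,4,6-trichlorobenzoic anhydride | C/C=C(/C)C(=O)OC(=O)c1c(Cl)cc(Cl)cc1Cl | intermediate
24 | 6α,10α-bis(angeloyloxy)-5αH-dauc-8-en-4β-ol, (1S,4R,5S,6S,10R) | C/C=C(/C)C(=O)O[C@H]1CC(C)=C[C@@H](OC(=O)/C(C)=C\C)[C@@]2(C)CC[C@@](O)(C(C)C)[C@H]12 | target

**Totals:** 13 steps; longest linear sequence 11 steps (steps 1–5 and 8–13).

**Steps most likely to fail**

Step 8. The carbenoid may be diverted (vinylogous addition, or the trans-divinylcyclopropane that does not rearrange), and the Lewis-acid closure may proceed with poor control of the ring fusion or of C4. The fallback sets out from 15, isolated after the thermal stage, and returns at 16. Selective cleavage of the enol silyl ether (Bu4NF buffered with AcOH, THF, −20 °C; the secondary allylic silyl ether reacts much more slowly) should give ethyl (3R,4S)-3-[(tert-butyldimethylsilyl)oxy]-4-methyl-4-(4-methyl-3-oxopentyl)-6-oxocyclohept-1-ene-1-carboxylate F1. An equilibrating base-mediated intramolecular aldol of this 1,6-diketone (KOt-Bu, t-BuOH/THF, 0 °C), in which aldol addition and enolisation at C5 are both reversible, should then funnel the material to the hydrogen-bonded trans-fused ketol 16.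

Step 7. The diazo group may be lost, the vinyldiazo ester may electrocyclise to a pyrazole, or an E/Z mixture may form during the dehydration.

Step 13. The angelate may isomerise to the tiglate, or acylation of the two hindered secondary hydroxyls may stay incomplete. The fallback sets out from 21 and returns at 24. Esterification with 2-[bis(2,2,2-trifluoroethoxy)phosphoryl]propanoic acid (2.5 equiv, DCC, DMAP, CH2Cl2) should give 5αH-dauc-8-ene-4β,6α,10α-triol 6,10-bis{2-[bis(2,2,2-trifluoroethoxy)phosphoryl]propanoate} F2. A double Still–Gennari olefination with acetaldehyde (KN(SiMe3)2, 18-crown-6, THF, −78 °C) should then build both Z-configured 2-methylbut-2-enoates in place.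

**Further compounds**
F1 | step 8 | ethyl (3R,4S)-3-[(tert-butyldimethylsilyl)oxy]-4-methyl-4-(4-methyl-3-oxopentyl)-6-oxocyclohept-1-ene-1-carboxylate | CC(C)C(=O)CC[C@@]1(C)CC(=O)CC(C(=O)OCC)=C[C@H]1O[Si](C)(C)C(C)(C)C
F2 | step 13 | 5αH-dauc-8-ene-4β,6α,10α-triol 6,10-bis{2-[bis(2,2,2-trifluoroethoxy)phosphoryl]propanoate} | CC(C(=O)O[C@H]1CC(C)=C[C@@H](OC(=O)C(C)P(=O)(OCC(F)(F)F)OCC(F)(F)F)[C@@]2(C)CC[C@@](O)(C(C)C)[C@H]12)P(=O)(OCC(F)(F)F)OCC(F)(F)F
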